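The target is cut at the bond between the bridging CH2 and the aromatic carbon of the butyrylphloroglucinol ring. The CH2 sits on C6 of the enolised 2-acetylcyclohexane-1,3,5-trione ring, flanked by the C1 and C5 carbonyls. It is therefore a latent exocyclic enone (quinone-methide-like) terminus, as in the presumed biosynthesis. In one operation a C6-dimethylaminomethyl Mannich base loses dimethylamine, and the resulting 6-methylene trione is captured by C5 of 3-geranylphlorobutyrophenone, its only unsubstituted ring carbon. The quaternary C4 stereocentre is set beforehand by enzymatic desymmetrisation of a geranyl(methyl)malonate and carried into the trione ring by a polyketide-type Claisen cyclisation.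

Key step: step 8

Assumption: pig liver esterase is taken to hydrolyse the pro-S ester group of diester 3, as it does with long-chain 2-alkyl-2-methylmalonates, so that the (R) half-ester results.
Remark: all β-triketone rings are tautomeric mixtures and are written in the enol form used for the target.

Step 1
Reactants: 1 dimethyl 2-methylmalonate; 2 geranyl bromide, (2E)-1-bromo-3,7-dimethylocta-2,6-diene
Product: 3 dimethyl 2-[(2E)-3,7-dimethylocta-2,6-dienyl]-2-methylmalonate (prochiral diester)
Conditions: NaH (1.1 equiv), THF, 0 °C; then 2 (1.0 equiv), 0 °C → rt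
Reagents that add atoms: none
Why: Malonic ester alkylation, in which the sodium enolate of 1 displaces the primary allylic bromide by SN2 with retention of the E alkene, and the product has no acidic C–H left, so the reaction should stop there.

Step 2
Reactants: 3 dimethyl 2-geranyl-2-methylmalonate
Product: 4 (2R,4E)-2-(methoxycarbonyl)-2,5,9-trimethyldeca-4,8-dienoic acid, the (R) half-ester
Conditions: pig liver esterase, 0.1 M phosphate buffer pH 7.5/DMSO 9:1, rt, pH-stat (1 M NaOH); then 1 M HCl to pH 2
Reagents that add atoms: water, O
Why: Enzymatic desymmetrisation of a prochiral 2,2-disubstituted malonate, in which the esterase should hydrolyse only the pro-S ester group (by analogy with long-chain 2-alkyl-2-methylmalonates) and thereby set the quaternary stereocentre as R, while the carboxylate formed is no substrate for a second hydrolysis.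

Step 3
Reactants: 4 (R) half-ester; 5 acetylacetone (pentane-2,4-dione)
Product: 7 methyl (2R,4E)-2-(3,5-dioxohexanoyl)-2,5,9-trimethyldeca-4,8-dienoate (triketo ester), via acyl imidazolide 6 (not isolated)
Conditions: 4, CDI (1.1 equiv), THF, rt; solution added at −78 °C to dilithio-5 [5 (3.2 equiv), LDA (6.4 equiv), THF, 0 °C], → −20 °C; 1 M HCl quench
Reagents that add atoms: 1,1'-carbonyldiimidazole, O=C(n1ccnc1)n1ccnc1 (imidazolyl group of 6 only; no atom of it remains in 7)
Why: Terminal (γ) acylation of a β-diketone dianion, in which the acyl imidazole is far more electrophilic than the hindered methyl ester, so the two carbonyl arms of the stereocentre stay differentiated, and the α-carbon bears no hydrogen and cannot form a ketene, so the configuration is kept.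

Step 4
Reactants: 7 triketo ester
Product: 8 (4R)-2-acetyl-4-[(2E)-3,7-dimethylocta-2,6-dienyl]-3,5-dihydroxy-4-methylcyclohexa-2,5-dien-1-one
Conditions: KOt-Bu (3 equiv), THF, 0 °C → rt; 1 M HCl
Reagents that add atoms: none
Why: Intramolecular Claisen (Dieckmann-type, polyketide-like) condensation, in which the carbanion between the two distal carbonyls attacks the ester in a 6-exo-trig closure, loss of methoxide and formation of the very stable β-triketone enolate drive the reaction (reversible O-acylation funnels to the same sink), and the hydrogen-free quaternary centre is untouched.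

Step 5
Reactants: 8 acetyl(geranyl)(methyl) trione
Product: 9 (4R)-2-acetyl-6-[(dimethylamino)methyl]-4-geranyl-3,5-dihydroxy-4-methylcyclohexa-2,5-dien-1-one (Mannich base, zwitterionic solid)
Conditions: CH2(NMe2)2 (1.1 equiv), CH2Cl2, 0 °C → rt; trituration with Et2O
Reagents that add atoms: bis(dimethylamino)methane, CN(C)CN(C)C
Why: Mannich reaction, in which the strongly acidic enol 8 protonates the aminal and the iminium ion so released is attacked by C6, the only unsubstituted ring carbon, while the secondary amine forms no stable enaminone with the acetyl group and the inner salt should separate before it reacts further.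

Step 6
Reactants: 10 phloroglucinol; 11 butyryl chloride
Product: 12 1-(2,4,6-trihydroxyphenyl)butan-1-one (phlorobutyrophenone)
Conditions: AlCl3 (3.5 equiv), CH2Cl2/PhNO2, 0 → 40 °C; ice/HCl
Reagents that add atoms: none
Why: Friedel–Crafts acylation of the threefold activated arene, where the first chelated acyl group deactivates the ring enough to favour monoacylation.

Step 7
Reactants: 12 phlorobutyrophenone; 2 geranyl bromide
Product: 13 1-{3-[(2E)-3,7-dimethylocta-2,6-dienyl]-2,4,6-trihydroxyphenyl}butan-1-one (3-geranylphlorobutyrophenone)
Conditions: 12 (1.3 equiv), 2 (1.0 equiv), K2CO3 (1.3 equiv), acetone, 50 °C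
Reagents that add atoms: none
Why: C-alkylation of the ambident acylphloroglucinolate by SN2 at the allylic bromide followed by rearomatisation, where the two free ring positions are equivalent and the deficit of bromide should curb double alkylation.

Step 8
Reactants: 9 Mannich base; 13 3-geranylphlorobutyrophenone
Product: 15 CNP0209203.1, (4R)-2-acetyl-6-[(3-butanoyl-5-geranyl-2,4,6-trihydroxyphenyl)methyl]-4-geranyl-3,5-dihydroxy-4-methylcyclohexa-2,5-dien-1-one, via 6-methylene trione 14 (not isolated)
Conditions: 9 (1.0 equiv), 13 (1.2 equiv), MeCN, 60 °C, slow N2 purge; dilute citric acid wash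
Reagents that add atoms: none
Why: On warming, the zwitterionic Mannich base 9 should lose dimethylamine by an E1cB retro-Michael elimination to give the 6-methylene trione 14, a quinone-methide-like acceptor whose CH2 terminus is activated by the C1 and C5 carbonyls; the phenolate of 13, formed by the liberated amine, adds through C5 in a conjugate (vinylogous Friedel–Crafts) addition, and tautomerisation restores the arene and the enolised trione. The closest known reaction types are the Mannich-base or formaldehyde route to methylene-bridged acylphloroglucinol dimers and the Knoevenagel–Michael union of cyclic β-triketones with acylphloroglucinols, and the step mirrors the presumed biosynthesis. No ring is closed and no stereocentre is formed; the C4 quaternary centre carries no hydrogen, lies outside the reacting π system and should be retained. Cross-coupling over homo-coupling is needed, and it is secured because the CH2 is pre-installed on one partner only, 14 is released slowly and 13 is present in slight excess. Site selectivity is secured because C5 is the only unsubstituted carbon of 13 and O-attack is reversible, so the C-alkylated product, stabilised by rearomatisation and by hydrogen bonds across the bridge, should accumulate. The trisubstituted alkenes of both geranyl chains are much poorer partners for 14 than the phenolate and should survive the acid-free conditions.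

Compound list
1 | dimethyl 2-methylmalonate | COC(=O)C(C)C(=O)OC | starting material
2 | geranyl bromide, (2E)-1-bromo-3,7-dimethylocta-2,6-diene | BrC/C=C(\C)CCC=C(C)C | starting material
3 | dimethyl 2-geranyl-2-methylmalonate | COC(=O)C(C)(C/C=C(\C)CCC=C(C)C)C(=O)OC | intermediate
4 | (2R,4E)-2-(methoxycarbonyl)-2,5,9-trimethyldeca-4,8-dienoic acid | OC(=O)[C@@](C)(C/C=C(\C)CCC=C(C)C)C(=O)OC | intermediate
5 | acetylacetone (pentane-2,4-dione) | CC(=O)CC(C)=O | starting material
6 | methyl (2R,4E)-2-(imidazol-1-ylcarbonyl)-2,5,9-trimethyldeca-4,8-dienoate (acyl imidazolide, not isolated) | COC(=O)[C@](C)(C/C=C(\C)CCC=C(C)C)C(=O)n1ccnc1 | intermediate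
7 | methyl (2R,4E)-2-(3,5-dioxohexanoyl)-2,5,9-trimethyldeca-4,8-dienoate | COC(=O)[C@](C)(C/C=C(\C)CCC=C(C)C)C(=O)CC(=O)CC(C)=O | intermediate
8 | (4R)-2-acetyl-4-geranyl-3,5-dihydroxy-4-methylcyclohexa-2,5-dien-1-one | O=C1C=C(O)[C@@](C)(C/C=C(\C)CCC=C(C)C)C(O)=C1C(C)=O | intermediate
9 | (4R)-2-acetyl-6-[(dimethylamino)methyl]-4-geranyl-3,5-dihydroxy-4-methylcyclohexa-2,5-dien-1-one | CN(C)CC1=C(O)[C@@](C)(C/C=C(\C)CCC=C(C)C)C(O)=C(C(C)=O)C1=O | intermediate
10 | phloroglucinol | Oc1cc(O)cc(O)c1 | starting material
11 | butyryl chloride | CCCC(=O)Cl | starting material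
12 | 1-(2,4,6-trihydroxyphenyl)butan-1-one | CCCC(=O)c1c(O)cc(O)cc1O | intermediate
13 | 1-(3-geranyl-2,4,6-trihydroxyphenyl)butan-1-one | CCCC(=O)c1c(O)c(C/C=C(\C)CCC=C(C)C)c(O)cc1O | intermediate
14 | 2-acetyl-4-geranyl-3-hydroxy-4-methyl-6-methylidenecyclohex-2-ene-1,5-dione, C4 arranged as in 8 (descriptor 4S through a priority change only; not isolated) | C=C1C(=O)[C@@](C)(C/C=C(\C)CCC=C(C)C)C(O)=C(C(C)=O)C1=O | intermediate
15 | CNP0209203.1 | CCCC(=O)c1c(O)c(C/C=C(\C)CCC=C(C)C)c(O)c(CC2=C(O)[C@@](C)(C/C=C(\C)CCC=C(C)C)C(O)=C(C(C)=O)C2=O)c1O | target

Total step count: 8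
Longest linear sequence: 6 (steps 1, 2, 3, 4, 5 and 8)

Steps most likely to fail

Step 8. Three processes may interfere. The liberated amine may promote retro-Michael exchange of the bridge after coupling, scrambling the product towards the symmetrical dimers. Retro-Mannich loss of the iminium unit may compete with loss of the amine. The methylene trione may self-condense before it is intercepted. The fallback sets out from 8 and comes back at 15 through 14, and it releases the methylene trione without any amine.
- Compound 8, aqueous formaldehyde and thiophenol (EtOH, rt, three-component Knoevenagel/thia-Michael reaction) should give the 6-(phenylsulfanylmethyl) derivative F1.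
- m-CPBA (1.0 equiv, CH2Cl2, −78 °C) oxidises the sulfide far faster than the trisubstituted alkenes and should give the sulfoxide F2.
- In the presence of 13 (toluene, rt → 40 °C) the sulfoxide should eliminate its sulfenic acid to the same intermediate 14, which 13 traps under neutral conditions to give 15.

Step 2. The lipophilic diester may be taken up poorly by the enzyme. Discrimination between the two enantiotopic ester groups may also be insufficient or of the opposite sense. The fallback sets out from 3 and comes back at 4 by chemical hydrolysis and classical resolution.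
- KOH (1.0 equiv, MeOH, rt) should give the racemic half-ester F3.
- (S)-1-Phenylethylamine converts it into the salt of the (R)-acid F4 and the salt of the (S)-acid F5, which should be separable by fractional crystallisation.
- Acidification of the former salt returns 4.

Step 3. Proton transfer from imidazole and from the product to the dianion may stall the acylation. Attack at the methyl ester instead of the acyl imidazole would erode the enantiomeric purity. Premature O-cyclisation may also intervene. The fallback sets out from 4 and 5 and comes back at 7, with a masked dianion under non-basic conditions.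
- Compound 4 and 1-chloro-N,N,2-trimethylpropenylamine (CH2Cl2, 0 °C) should give the acid chloride F6.
- Compound 5 is silylated (TMSCl, Et3N) to (Z)-4-(trimethylsilyloxy)pent-3-en-2-one F7 and then (LDA, TMSCl, THF, −78 °C) to 2,4-bis(trimethylsilyloxy)penta-1,3-diene F8.
- The acid chloride and the diene (CH2Cl2, −78 °C → rt) should combine at the terminal diene carbon in a vinylogous Mukaiyama-type acylation, and mild aqueous work-up gives 7.

Further compounds
F1 | step 8 | 2-acetyl-4-geranyl-3,5-dihydroxy-4-methyl-6-(phenylsulfanylmethyl)cyclohexa-2,5-dien-1-one, C4 arranged as in 8 (descriptor 4S through a priority change only) | O=C1C(CSc2ccccc2)=C(O)[C@@](C)(C/C=C(\C)CCC=C(C)C)C(O)=C1C(C)=O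
F2 | step 8 | 2-acetyl-4-geranyl-3,5-dihydroxy-4-methyl-6-(phenylsulfinylmethyl)cyclohexa-2,5-dien-1-one, C4 arranged as in 8, both configurations at sulfur | O=C1C(CS(=O)c2ccccc2)=C(O)[C@@](C)(C/C=C(\C)CCC=C(C)C)C(O)=C1C(C)=O
F3 | step 2 | racemic (4E)-2-(methoxycarbonyl)-2,5,9-trimethyldeca-4,8-dienoic acid | COC(=O)C(C)(C/C=C(\C)CCC=C(C)C)C(=O)O
F4 | step 2 | (S)-1-phenylethylammonium (2R,4E)-2-(methoxycarbonyl)-2,5,9-trimethyldeca-4,8-dienoate | COC(=O)[C@](C)(C/C=C(\C)CCC=C(C)C)C(=O)[O-].C[C@H]([NH3+])c1ccccc1
F5 | step 2 | (S)-1-phenylethylammonium (2S,4E)-2-(methoxycarbonyl)-2,5,9-trimethyldeca-4,8-dienoate | COC(=O)[C@@](C)(C/C=C(\C)CCC=C(C)C)C(=O)[O-].C[C@H]([NH3+])c1ccccc1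
F6 | step 3 | methyl (4E)-2-(chlorocarbonyl)-2,5,9-trimethyldeca-4,8-dienoate, C2 arranged as in 4 (descriptor 2S through a priority change only) | COC(=O)[C@](C)(C/C=C(\C)CCC=C(C)C)C(=O)Cl
F7 | step 3 | (Z)-4-(trimethylsilyloxy)pent-3-en-2-one | CC(=O)/C=C(/C)O[Si](C)(C)C
F8 | step 3 | (3Z)-2,4-bis(trimethylsilyloxy)penta-1,3-diene | C=C(O[Si](C)(C)C)/C=C(/C)O[Si](C)(C)C
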